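(The numbers in the tables were computed on assumed constants.)

The number I started from was 1.10, the equivalents c_X/c_J as charged in this flask. X may turn J into Q and Z into G, but it may also be lost by itself to E and L, so I wanted to learn what one equivalent of X buys.

| flask | J | Z | X | remark | time |
|---|---|---|---|---|---|
| north-west | 0.050 M | 0.050 M | 0.077 M | run made earlier |  |
| north | 0.050 M | 0.050 M | 0.12 M | run made earlier |  |
| north-east | 0.10 M | 0.10 M | 0.055 M | run made earlier |  |
| flask | 0.050 M | 0.050 M | 0.0550 M |  | 8.0 h |

| run | time / h | Z / % | J / % |
|---|---|---|---|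
| north-west | 0.667 | 49.0 | 33.9 |
| north-west | 1.00 | 49.4 | 32.3 |
| north-west | 2.00 | 48.7 | 31.3 |
| north-west | 3.00 | 49.1 | 32.9 |
| north-west | 5.00 | 49.5 | 31.6 |
| north-west | 8.00 | 49.1 | 31.1 |
| north | 0.500 | 49.1 | 30.5 |
| north | 1.50 | 48.5 | 27.4 |
| north | 3.00 | 48.6 | 26.8 |
| north | 4.00 | 48.6 | 27.9 |
| north | 6.00 | 49.9 | 27.1 |
| north | 8.00 | 48.2 | 27.2 |
| north-east | 0.667 | 49.0 | 39.8 |
| north-east | 1.33 | 49.6 | 38.7 |
| north-east | 2.50 | 48.8 | 38.7 |
| north-east | 4.00 | 49.3 | 38.2 |
| north-east | 8.00 | 49.1 | 38.4 |

(each reading ± 0.5 percentage points)

- whether the excess of Z over J among what is left of the two reaches 99% by 8.0 h (yes / no)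
- the highest excess of Z over J among what is left of the two up to 8.0 h

- X is single-handed; J and Z are mirror images of each other, charged as a racemate, each of them at the stated concentration
- the analysis behind the earlier runs scatters by 0.5 percentage points, standard deviation
- what may be going on: X + J -> Q; Q <-> G; X + Z -> G; X -> E; 2 X -> L
- the handed part of X does not stay in what it makes, so the products of the two hands are mirror images too

In each run J fell and then lay flat within the scatter, while the readings of Z stayed between 48.2% and 49.9%. I took the mean of the last 3 readings of J as its plateau, and called ln(charged J / plateau J) the depth. It read 0.263 at 0.550 equivalents (north-east), 0.450 at 1.54 (north-west) and 0.601 at 2.40 (north). The two outer runs give 0.183, the depth gained per equivalent of X.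

Was one number enough? The north-east run held twice the J of the others, yet its line to the north run puts north-west J at 32.1%, against a plateau of 31.9%, a gap inside the scatter of 0.5 percentage points. So I used it.

For this flask the line gave depth 0.364 and J at 34.8%. With Z taken from the last north-east reading, I reckoned a plateau excess of 17.1%. Reaching 99% with Z held there asks for depth 5.31, far beyond that, so my answer was no.

The forecast said no and 17%, holding that “X dies before it finishes the job”.

The flask gave no and 16.5%. At 8.00 h, X, the limiting reagent, stood at 0% of its charge, with 71% of the charged J left.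

    X + J → Q (k = 0.00680 /M/s)
    Q ⇌ G (k = 5.50 × 10⁻⁴ /s)
    X + Z → G (k = 2.90 × 10⁻⁴ /M/s)
    X → E (k = 4.80 × 10⁻⁴ /s)
    2 X → L (k = 0.00610 /M/s)

In a neighbour flask charged with 0.14 M of X, 2.80 equiv, 0.183 carried the north depth to 0.675, so I reckoned J at 25.5% and, with Z again from the last north-east reading, an excess of 31.7%. Computed, that flask ended with J at 25.5% and a top of 31.2%.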